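Remarks on the chemistry
- Locants follow the ring numbering set out under "Structural features".
- By the sequence rule the C8 alkenylstannane of the open-chain precursor is E, because tin outranks C7. It becomes the Z exocyclic alkene of the cyclised product, and is named E below.
- Compounds 12 to 21 are racemic at C6 (12 also at C11). This has no consequence, because C6 ends as a carbonyl carbon.
- But-3-en-1-ylzinc bromide (6) is taken as the commercial THF solution.

## Structural features

The target is a ten-membered carbocycle numbered C1 (quaternary oxirane carbon carrying the acetoxymethyl carbon C1′), C2, C3, C4=C5 (methyl on C5), C6 (ketone), C7, C8, C9, C10 (oxirane CH). C11 is exocyclic on C8 and carries a methyl group and the second acetoxymethyl carbon C12. One oxirane is fused to the ring at C1–C10 (ring carbons C2 and C9 cis on it). The other is spiro at C8 and spans C8–C11 (C9 cis to the C11 methyl), and the C4=C5–C6=O enone is E, so the ring contains a trans double bond. The four stereocentres (1R, 10R, 8S, 11R) form two vicinal pairs, C1/C10 and C8/C11, separated only by the C9 methylene. Fragile points are the β,γ-epoxy ketone (C6=O, C7H2, C8 oxirane), which can open by E1cB elimination under base, the two highly substituted acid-labile oxiranes, and the primary acetates. Each oxirane is a 2,3-epoxy alcohol ester, so each stereocentre pair is the retron of a Sharpless epoxidation (C1′–OH on C1=C10, C12–OH on C11=C8), and one tartrate enantiomer serves both. The real difficulty is therefore the achiral ten-membered trienone underneath: a strained ring with an E-enone, a ring alkene of fixed geometry, and an exocyclic tetrasubstituted alkene whose CH3 and CH2O ends must be placed correctly. In that trienone C9 is a doubly allylic methylene between sp2 C8 and sp2 C10. The key step exploits this by making C8–C9 from an allyl electrophile (C9–C10–C1) and an alkenyl nucleophile (C8), the polarity a germacrene cyclase uses for the same ring bond.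

## Logic of the disconnections

27 to 26: the two acyl C–O bonds are cut. The free primary hydroxyls are the directing groups for epoxidation, so esterification has to be last. The forward step must be cold and only weakly basic, because C7–H is acidic and the C8 oxirane is a β-leaving group.

26 to 24 (through 25): the four oxirane C–O bonds (C1–O, C10–O, C8–O, C11–O) are cut. All four stereocentres disappear and 24 is achiral. The forward step needs the same facial sense at both allylic alcohols, an enone that stays inert, and reagent control strong enough to override any conformational bias of the ring in the second epoxidation.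

24 to 23: the two O–Si bonds are cut. The silyl ethers mask the hydroxyls through the organometallic steps. Their removal must not enolise the β,γ-unsaturated ketone.

23 to 22: the C8–C9 ring bond is cut. It is the only ring bond with an sp2 carbon that can carry a metal on one side and an allylic carbon that can carry a leaving group on the other. Cutting it opens the ring to an acyclic chain with no stereocentres, in which all three alkene geometries can be set by acyclic or small-ring chemistry. The forward step must bond at C9 and not C1, keep both alkene geometries, run without base, and favour ring closure over oligomerisation.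

22 to 21 to 20 to 18: functional-group changes only. The C6 carbonyl comes from the carbinol in the last step before ring closure, so the β,γ-unsaturated ketone exists for a single step. The C12 silyl ether comes from the primary hydroxyl of 20. The diol 20 is traced back to the six-membered lactone 18, whose ring ties C12 and C7 to the same side of C8=C11. The reduction must open the lactone fully without touching the allylic chloride or the C–Sn bond.

18 to 16 to 15 to 14: C9–Cl is traced to C9–OH, C8–Sn to the C8 enol triflate, and the C9 hydroxyl to its 4-methoxybenzyl ether. The order is dictated by compatibility: the chloride can only be made after the palladium-catalysed stannylation, and the oxidative ether cleavage is placed before tin is present.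

14 to 13 to 12: the O–S bond and then the lactone C12–O bond are cut. 13 is the enol of a cyclic β-keto ester, and the ring is the control element for the tetrasubstituted alkene. Sulfonylation must occur on the C8 oxygen.

12 to 9 and 10: the C6–C7 bond is cut (aldol). One step joins the four-carbon unit C7–C8–C11(CH3)–C12, and 10 is commercial. The dianion must react at its terminal carbon and add 1,2 to the enal.

9 to 7 and 8: the C4=C5 double bond is cut (cross-metathesis). The forward step must be E-selective and must engage only the terminal alkene of 7.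

7 to 5 and 6: the C1–C2 bond is cut (sp2–sp3 coupling). The alkene geometry of 5 must be retained.

5 to 4 to 2 to 1: the C1–I and C10–H bonds across the alkyne of 2 are cut, then the protecting groups. Hydroxyl-directed anti hydrometalation puts C1′ trans to C9 and leaves the two oxygens differentiated from the start (free at C9, silylated at C1′). A carbometalation of the free diol 1 would give an undifferentiated diol, and carbometalation of a monoether risks β-elimination to an allene. The forward step must be kept cold so that the β-silyloxy alkenylaluminate does not eliminate.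

## Other disconnections considered

Alternative 1: The cut is the four oxirane C–O bonds, made on an open chain before any ring exists. In the forward direction Ti(OiPr)4, D-(−)-diethyl tartrate and tBuOOH would convert the acyclic skipped dienediol A2 into the bis-epoxy diol A1, and the ring would be closed later at C5–C6 from the C5 alkenyl iodide and a C6 aldehyde (CrCl2/NiCl2), followed by oxidation. In its favour, acyclic allylic alcohols are the best-behaved Sharpless substrates, no ketone or medium-ring conformation interferes, and no hindered stannane has to cyclise. On stereochemical predictability this alternative is better than the chosen plan. Against it, both oxiranes of A1 must survive aldehyde formation, a Lewis-acidic chromium-mediated ring closure with halide present, and a carbinol oxidation. The C8 oxirane is β to the C6 carbonyl as soon as that carbonyl exists, and a throwaway C6 stereocentre is created. A2 still needs the C8–C9 union and the tetrasubstituted geometry solved, so the alkene problem is equal in both plans. Step economy is equal or slightly worse, because C6 needs two extra oxidation-level changes. The chosen plan places the risk in the epoxidation, the alternative in the ring closure.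

Alternative 2: The cut is C2–C3, formed while a σ-bond of a six-membered ring is cleaved. In the forward direction KN(SiMe3)2 and 18-crown-6 would convert the tertiary cyclohexanol A4 (isopropenyl on the carbinol carbon, vinyl on the neighbouring quaternary carbon) into its alkoxide, a [3,3] shift would expand the ring, and PhNTf2 would trap the enolate as the enol triflate A3. In its favour, the ring forms by a concerted, strain-releasing, irreversible rearrangement that needs neither high dilution nor tin, and a chair transition state sets the E C4=C5 alkene. As a ring-forming event it is better than the chosen plan. Against it, A3 has the C1 methyl cis to C9, whereas 27 needs the oxygenated carbon on C1 trans to C9, and that methyl still has to be oxidised after the triflate is reduced. The exocyclic tetrasubstituted C8=C11 alkene would have to come from a C8 ketone with no element to tell CH3 from CH2O. The two stereocentres of A3 are built only to be destroyed. Structurally the chosen plan fixes all three alkene geometries before the ring is closed, and the alternative leaves two open. The alternative is also clearly longer after its key step.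

Alternative 3: The cut traces both ring alkenes (C4=C5 and C1=C10) to the central cyclobutane of the tricyclic enone–cyclobutene photoadduct A6. In the forward direction flash thermolysis would cleave C1–C4 and C5–C10 and open the six-membered ring into the cyclodecadienone A5. In its favour, an inexpensive carvone-type ring supplies C5–C10 with the C8 side chain, one step delivers the E C4=C5 and ring-cis C1=C10 pattern that 24 also has, and no tin or palladium is needed. On ring-alkene geometry it is the equal of the chosen plan, and arguably better because both alkenes come from one step. Against it, the 1,5-diene of A5 can undergo Cope rearrangement at the temperature of its formation. The acrylate must be isomerised into the tetrasubstituted C8=C11 position with CH2O cis to C7 without a control element, and its ester reduced beside the C6 ketone. The C8 stereocentre is erased, so the chirality of the starting ring buys nothing and the stereocentres would still come from a Sharpless step. The mechanism (photocycloaddition, then thermal cycloreversion) scales less easily than the solution chemistry of the chosen plan. Step economy up to the ring is better, after the ring worse.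

Key step: step 15

## Steps

Step 1
Reactants: 1 2-butyne-1,4-diol
Product: 2 4-[(tert-butyldimethylsilyl)oxy]but-2-yn-1-ol
Conditions: NaH (1.0 equiv), THF, 0 °C; TBSCl (1.0 equiv), 0 °C to rt
Reagents that add atoms: tert-butyldimethylsilyl chloride, CC(C)(C)[Si](C)(C)Cl
Why: O-silylation of a symmetrical diol through its sparingly soluble monosodium alkoxide, which should react before a second deprotonation occurs; any bis-ether is removed by chromatography.

Step 2
Reactants: 2 4-[(tert-butyldimethylsilyl)oxy]but-2-yn-1-ol
Product: 4 (2Z)-4-[(tert-butyldimethylsilyl)oxy]-3-iodobut-2-en-1-ol, via cyclic alkenylaluminate 3 (not isolated)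
Conditions: NaAlH2(OCH2CH2OMe)2 (1.5 equiv), THF, 0 °C; EtOAc; I2, −78 to 0 °C
Reagents that add atoms: iodine, [I][I]
Why: Hydroxyl-directed anti hydroalumination of a propargylic alcohol puts hydride on the proximal alkyne carbon (C10) and aluminium on the distal one (C1) in a five-membered chelate; iododealumination with retention gives iodine cis to C9, so C1′ is trans to C9. Keeping the mixture at or below 0 °C should prevent β-elimination of the silyloxy group to an allene.

Step 3
Reactants: 4 (2Z)-4-[(tert-butyldimethylsilyl)oxy]-3-iodobut-2-en-1-ol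
Product: 5 tert-butyl{[(2Z)-2-iodo-4-[(4-methoxybenzyl)oxy]but-2-en-1-yl]oxy}dimethylsilane
Conditions: NaH, 4-methoxybenzyl chloride, Bu4NI (cat.), THF–DMF, 0 °C to rt
Reagents that add atoms: 4-methoxybenzyl chloride, COc1ccc(CCl)cc1
Why: Williamson etherification of the C9 hydroxyl; the 4-methoxybenzyl ether is orthogonal to the silyl ether, inert to the organozinc, dianion and triflation steps, and removable oxidatively.

Step 4
Reactants: 5 tert-butyl{[(2Z)-2-iodo-4-[(4-methoxybenzyl)oxy]but-2-en-1-yl]oxy}dimethylsilane; 6 but-3-en-1-ylzinc bromide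
Product: 7 tert-butyl{[(2E)-2-(but-3-en-1-yl)-4-[(4-methoxybenzyl)oxy]but-2-en-1-yl]oxy}dimethylsilane
Conditions: Pd(dppf)Cl2·CH2Cl2 (5 mol %), THF, rt to 45 °C
Reagents that add atoms: none
Why: Negishi sp2–sp3 coupling forms C1–C2 with retention at the alkenyl carbon, so C2 ends cis to C9; the bidentate ligand favours reductive elimination over β-hydride loss, and the allylic ethers do not ionise.

Step 5
Reactants: 7 tert-butyl{[(2E)-2-(but-3-en-1-yl)-4-[(4-methoxybenzyl)oxy]but-2-en-1-yl]oxy}dimethylsilane; 8 methacrolein
Product: 9 (2E,6E)-6-{[(tert-butyldimethylsilyl)oxy]methyl}-8-[(4-methoxybenzyl)oxy]-2-methylocta-2,6-dienal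
Conditions: methacrolein (8 equiv), second-generation Hoveyda–Grubbs catalyst RuCl2(H2IMes)(=CH-C6H4-2-OiPr) (5 mol %), CH2Cl2, 40 °C
Reagents that add atoms: none
Why: Olefin cross-metathesis of the terminal alkene with a 1,1-disubstituted enal forms C4=C5 with the thermodynamically preferred E geometry; the trisubstituted C1=C10 alkene is too hindered to take part.

Step 6
Reactants: 9 (2E,6E)-6-{[(tert-butyldimethylsilyl)oxy]methyl}-8-[(4-methoxybenzyl)oxy]-2-methylocta-2,6-dienal; 10 methyl 2-methyl-3-oxobutanoate
Product: 12 methyl (6E,10E)-10-{[(tert-butyldimethylsilyl)oxy]methyl}-5-hydroxy-12-[(4-methoxybenzyl)oxy]-2,6-dimethyl-3-oxododeca-6,10-dienoate (diastereomer mixture), via dianion 11 (not isolated)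
Conditions: 10 (1.6 equiv), NaH, THF, 0 °C; nBuLi, 0 °C; 9, −78 °C; AcOH quench
Reagents that add atoms: none
Why: Acetoacetate dianion aldol: the more basic terminal carbanion (future C7) adds 1,2 to the enal carbonyl (C6) to form C6–C7. The new centres at C6 and C11 are uncontrolled and are erased later.

Step 7
Reactants: 12 methyl (6E,10E)-10-{[(tert-butyldimethylsilyl)oxy]methyl}-5-hydroxy-12-[(4-methoxybenzyl)oxy]-2,6-dimethyl-3-oxododeca-6,10-dienoate
Product: 13 rac-4-hydroxy-3-methyl-6-[(2E,6E)-6-{[(tert-butyldimethylsilyl)oxy]methyl}-8-[(4-methoxybenzyl)oxy]octa-2,6-dien-2-yl]-5,6-dihydro-2H-pyran-2-one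
Conditions: K2CO3, MeOH, 0 °C to rt; cold dilute HCl to pH 4
Reagents that add atoms: none
Why: Lactonisation of a δ-hydroxy-β-keto ester, driven by formation of the stabilised enolate of the cyclic β-keto lactone; the six-membered ring puts C12 and C7 on the same side of the C8–C11 enol.

Step 8
Reactants: 13 rac-4-hydroxy-3-methyl-6-[(2E,6E)-6-{[(tert-butyldimethylsilyl)oxy]methyl}-8-[(4-methoxybenzyl)oxy]octa-2,6-dien-2-yl]-5,6-dihydro-2H-pyran-2-one
Product: 14 rac-6-[(2E,6E)-6-{[(tert-butyldimethylsilyl)oxy]methyl}-8-[(4-methoxybenzyl)oxy]octa-2,6-dien-2-yl]-3-methyl-2-oxo-5,6-dihydro-2H-pyran-4-yl trifluoromethanesulfonate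
Conditions: Tf2O, iPr2NEt, CH2Cl2, −78 °C
Reagents that add atoms: trifluoromethanesulfonic anhydride, O=S(=O)(OS(=O)(=O)C(F)(F)F)C(F)(F)F
Why: Enol triflate formation by O-sulfonylation of the acidic vinylogous acid at the C8 oxygen; the ring holds the C8=C11 geometry.

Step 9
Reactants: 14 rac-6-[(2E,6E)-6-{[(tert-butyldimethylsilyl)oxy]methyl}-8-[(4-methoxybenzyl)oxy]octa-2,6-dien-2-yl]-3-methyl-2-oxo-5,6-dihydro-2H-pyran-4-yl trifluoromethanesulfonate
Product: 15 rac-6-[(2E,6E)-6-{[(tert-butyldimethylsilyl)oxy]methyl}-8-hydroxyocta-2,6-dien-2-yl]-3-methyl-2-oxo-5,6-dihydro-2H-pyran-4-yl trifluoromethanesulfonate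
Conditions: DDQ (1.2 equiv), CH2Cl2–pH 7 buffer, 0 °C
Reagents that add atoms: none
Why: Oxidative cleavage of the 4-methoxybenzyl ether by benzylic hydride abstraction and hydrolysis; it is placed before tin is introduced and before any ketone exists, and the electron-poor triflate and the silyl ether should be inert.

Step 10
Reactants: 15 rac-6-[(2E,6E)-6-{[(tert-butyldimethylsilyl)oxy]methyl}-8-hydroxyocta-2,6-dien-2-yl]-3-methyl-2-oxo-5,6-dihydro-2H-pyran-4-yl trifluoromethanesulfonate
Product: 16 rac-6-[(2E,6E)-6-{[(tert-butyldimethylsilyl)oxy]methyl}-8-hydroxyocta-2,6-dien-2-yl]-3-methyl-4-(trimethylstannyl)-5,6-dihydro-2H-pyran-2-one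
Conditions: Me3SnSnMe3 (1.5 equiv), Pd(PPh3)4 (5 mol %), LiCl (6 equiv), THF, 60 °C
Reagents that add atoms: hexamethylditin, C[Sn](C)(C)[Sn](C)(C)C
Why: Palladium-catalysed stannylation of an enol triflate with a distannane (oxidative addition, Sn–Sn transmetalation, reductive elimination); C–Sn replaces C–O with retention, so tin is cis to the C11 methyl, and the free allylic alcohol is not ionised under these neutral conditions.

Step 11
Reactants: 16 rac-6-[(2E,6E)-6-{[(tert-butyldimethylsilyl)oxy]methyl}-8-hydroxyocta-2,6-dien-2-yl]-3-methyl-4-(trimethylstannyl)-5,6-dihydro-2H-pyran-2-one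
Product: 18 rac-6-[(2E,6E)-8-chloro-6-{[(tert-butyldimethylsilyl)oxy]methyl}octa-2,6-dien-2-yl]-3-methyl-4-(trimethylstannyl)-5,6-dihydro-2H-pyran-2-one, via allylic mesylate 17 (not isolated)
Conditions: MsCl, LiCl, 2,4,6-collidine, DMF, 0 °C
Reagents that add atoms: lithium chloride, [Li+].[Cl-]; methanesulfonyl chloride (second chloride source), CS(=O)(=O)Cl
Why: Mesylation in situ and SN2 displacement by chloride at the primary allylic carbon without allylic transposition; the weak base tolerates the alkenylstannane and the lactone.

Step 12
Reactants: 18 rac-6-[(2E,6E)-8-chloro-6-{[(tert-butyldimethylsilyl)oxy]methyl}octa-2,6-dien-2-yl]-3-methyl-4-(trimethylstannyl)-5,6-dihydro-2H-pyran-2-one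
Product: 20 rac-(2E,6E,10E)-10-{[(tert-butyldimethylsilyl)oxy]methyl}-12-chloro-2,6-dimethyl-3-(trimethylstannyl)dodeca-2,6,10-triene-1,5-diol, via lactol 19 (not isolated)
Conditions: iBu2AlH (3.5 equiv), CH2Cl2, −78 to −30 °C; aqueous KNaC4H4O6
Reagents that add atoms: none
Why: Double 1,2-hydride reduction of the unsaturated δ-lactone (lactol, then its open hydroxy-enal form) gives the ene-1,5-diol; no bond to C8 or C11 is broken, so the ring-imposed alkene geometry is kept. Allylic halides and alkenylstannanes are known to tolerate this hydride at low temperature.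

Step 13
Reactants: 20 rac-(2E,6E,10E)-10-{[(tert-butyldimethylsilyl)oxy]methyl}-12-chloro-2,6-dimethyl-3-(trimethylstannyl)dodeca-2,6,10-triene-1,5-diol
Product: 21 rac-(2E,6E,10E)-1-[(tert-butyldimethylsilyl)oxy]-10-{[(tert-butyldimethylsilyl)oxy]methyl}-12-chloro-2,6-dimethyl-3-(trimethylstannyl)dodeca-2,6,10-trien-5-ol
Conditions: TBSCl (1.1 equiv), imidazole, CH2Cl2, 0 °C
Reagents that add atoms: tert-butyldimethylsilyl chloride, CC(C)(C)[Si](C)(C)Cl
Why: Chemoselective silylation of the primary C12 hydroxyl over the more hindered secondary C6 hydroxyl; the allylic chloride should survive brief cold contact with imidazole.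

Step 14
Reactants: 21 rac-(2E,6E,10E)-1-[(tert-butyldimethylsilyl)oxy]-10-{[(tert-butyldimethylsilyl)oxy]methyl}-12-chloro-2,6-dimethyl-3-(trimethylstannyl)dodeca-2,6,10-trien-5-ol
Product: 22 (2E,6E,10E)-1-[(tert-butyldimethylsilyl)oxy]-10-{[(tert-butyldimethylsilyl)oxy]methyl}-12-chloro-2,6-dimethyl-3-(trimethylstannyl)dodeca-2,6,10-trien-5-one
Conditions: Dess–Martin periodinane, pyridine, CH2Cl2, 0 °C
Reagents that add atoms: none
Why: Buffered Dess–Martin oxidation of the secondary allylic alcohol to the enone; the β,γ-unsaturated ketone is formed only now, under neutral conditions, and is used at once.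

Step 15
Reactants: 22 (2E,6E,10E)-1-[(tert-butyldimethylsilyl)oxy]-10-{[(tert-butyldimethylsilyl)oxy]methyl}-12-chloro-2,6-dimethyl-3-(trimethylstannyl)dodeca-2,6,10-trien-5-one
Product: 23 (2E,6E,9Z)-6-{[(tert-butyldimethylsilyl)oxy]methyl}-9-{1-[(tert-butyldimethylsilyl)oxy]propan-2-ylidene}-2-methylcyclodeca-2,6-dien-1-one
Conditions: Pd2(dba)3·CHCl3 (10 mol %), AsPh3 (40 mol %), CuI (20 mol %), degassed DMF–THF, 40 °C, syringe-pump addition to about 1 mM
Reagents that add atoms: none
Why: Intramolecular Stille coupling: zerovalent palladium displaces chloride at C9 to give an η3-allyl complex over C9–C10–C1, the C8–Sn bond is transmetalated (helped by CuI through a transient alkenylcopper in DMF), and reductive elimination joins C8 to C9. The closest known reaction type is the Stille macrocyclisation of allylic halides with alkenylstannanes; the weakly bound AsPh3 is chosen because transmetalation of a fully substituted stannane should be rate-limiting. The ten-membered ring closes by C–C reductive elimination at the unsubstituted allyl terminus from an eleven-membered palladacycle, leaving C1=C10 endocyclic and C8=C11 exocyclic; bonding at C1 would need an eight-membered ring with a new quaternary carbon and is disfavoured on both counts. No stereocentre is formed. The step needs regioselectivity for C9 over C1 (steric), retention of the C1=C10 geometry (syn/anti exchange would require a σ-allyl at tertiary C1, while the accessible σ-allyl at C9 only exchanges hydrogens), retention at C8 (transmetalation and reductive elimination both retain configuration), and no migration of C8=C11 into conjugation (no base is present). Slow addition at high dilution favours ring closure over oligomerisation.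

Step 16
Reactants: 23 (2E,6E,9Z)-6-{[(tert-butyldimethylsilyl)oxy]methyl}-9-{1-[(tert-butyldimethylsilyl)oxy]propan-2-ylidene}-2-methylcyclodeca-2,6-dien-1-one
Product: 24 (2E,6E,9Z)-6-(hydroxymethyl)-9-(1-hydroxypropan-2-ylidene)-2-methylcyclodeca-2,6-dien-1-one
Conditions: HF·pyridine, pyridine, THF, 0 °C to rt
Reagents that add atoms: none
Why: Fluoride-mediated cleavage of both primary silyl ethers under buffered, slightly acidic conditions; basic fluoride sources are avoided so that C7 is not enolised.

Step 17
Reactants: 24 (2E,6E,9Z)-6-(hydroxymethyl)-9-(1-hydroxypropan-2-ylidene)-2-methylcyclodeca-2,6-dien-1-one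
Product: 26 bis-epoxy diol with (1R,10R)-1,10-oxirane and (8S,11R)-8,11-spiro-oxirane on the E-enone ring, via spiro-monoepoxide 25 (not isolated)
Conditions: Ti(OiPr)4 (0.3 equiv), D-(−)-diethyl tartrate (0.4 equiv), tBuOOH (4 equiv, anhydrous), 4 Å sieves, CH2Cl2, −25 °C
Reagents that add atoms: tert-butyl hydroperoxide, CC(C)(C)OO
Why: Twofold Sharpless asymmetric epoxidation: D-(−)-tartrate, the enantiomer that turns (E)-allylic alcohols into (2R,3R)-epoxy alcohols, should deliver oxygen to give 8S,11R at the C12-carbinol alkene (expected to react first, being the more electron-rich) and 1R,10R at the C1′-carbinol alkene. The enone has no directing hydroxyl and is electron-poor, so it should stay intact, and material epoxidised with the minor sense ends as separable diastereomers, which raises the enantiomeric purity of 26.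

Step 18
Reactants: 26 bis-epoxy diol with (1R,10R)-1,10-oxirane and (8S,11R)-8,11-spiro-oxirane
Product: 27 target diacetate CNP0185847.3
Conditions: Ac2O, pyridine, DMAP (cat.), CH2Cl2, 0 °C
Reagents that add atoms: acetic anhydride, CC(=O)OC(C)=O
Why: Acylation of the two primary hydroxyls; cold, weakly basic conditions should avoid E1cB opening of the β,γ-epoxy ketone, and no stereocentre is touched.

## Compound list

1 | 2-butyne-1,4-diol | OCC#CCO | starting material
2 | 4-[(tert-butyldimethylsilyl)oxy]but-2-yn-1-ol | CC(C)(C)[Si](C)(C)OCC#CCO | intermediate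
3 | sodium alkenyl(alkoxy)bis(2-methoxyethoxy)aluminate, five-membered O–Al–C chelate from anti hydroalumination of 2 | [Na+].COCCO[Al-]1(OCCOC)OC/C=C1/CO[Si](C)(C)C(C)(C)C | intermediate (not isolated)
4 | (2Z)-4-[(tert-butyldimethylsilyl)oxy]-3-iodobut-2-en-1-ol | OC/C=C(\I)CO[Si](C)(C)C(C)(C)C | intermediate
5 | tert-butyl{[(2Z)-2-iodo-4-[(4-methoxybenzyl)oxy]but-2-en-1-yl]oxy}dimethylsilane | COc1ccc(COC/C=C(\I)CO[Si](C)(C)C(C)(C)C)cc1 | intermediate
6 | but-3-en-1-ylzinc bromide | C=CCC[Zn]Br | starting material
7 | tert-butyl{[(2E)-2-(but-3-en-1-yl)-4-[(4-methoxybenzyl)oxy]but-2-en-1-yl]oxy}dimethylsilane | COc1ccc(COC/C=C(\CCC=C)CO[Si](C)(C)C(C)(C)C)cc1 | intermediate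
8 | methacrolein (2-methylprop-2-enal) | CC(=C)C=O | starting material
9 | (2E,6E)-6-{[(tert-butyldimethylsilyl)oxy]methyl}-8-[(4-methoxybenzyl)oxy]-2-methylocta-2,6-dienal | COc1ccc(COC/C=C(\CC/C=C(\C)C=O)CO[Si](C)(C)C(C)(C)C)cc1 | intermediate
10 | methyl 2-methyl-3-oxobutanoate (methyl 2-methylacetoacetate) | COC(=O)C(C)C(C)=O | starting material
11 | sodium lithium dienolate (dianion) of 10 | [Na+].[Li+].C=C([O-])C(C)=C([O-])OC | intermediate (not isolated)
12 | methyl (6E,10E)-10-{[(tert-butyldimethylsilyl)oxy]methyl}-5-hydroxy-12-[(4-methoxybenzyl)oxy]-2,6-dimethyl-3-oxododeca-6,10-dienoate, diastereomer mixture | COC(=O)C(C)C(=O)CC(O)/C(C)=C/CC/C(=C\COCc1ccc(OC)cc1)CO[Si](C)(C)C(C)(C)C | intermediate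
13 | rac-4-hydroxy-3-methyl-6-[(2E,6E)-6-{[(tert-butyldimethylsilyl)oxy]methyl}-8-[(4-methoxybenzyl)oxy]octa-2,6-dien-2-yl]-5,6-dihydro-2H-pyran-2-one | CC1=C(O)CC(OC1=O)/C(C)=C/CC/C(=C\COCc2ccc(OC)cc2)CO[Si](C)(C)C(C)(C)C | intermediate
14 | 4-trifluoromethanesulfonate (C8 enol triflate) of 13 | CC1=C(OS(=O)(=O)C(F)(F)F)CC(OC1=O)/C(C)=C/CC/C(=C\COCc2ccc(OC)cc2)CO[Si](C)(C)C(C)(C)C | intermediate
15 | enol triflate with free C9 hydroxyl | CC1=C(OS(=O)(=O)C(F)(F)F)CC(OC1=O)/C(C)=C/CC/C(=C\CO)CO[Si](C)(C)C(C)(C)C | intermediate
16 | rac-6-[(2E,6E)-6-{[(tert-butyldimethylsilyl)oxy]methyl}-8-hydroxyocta-2,6-dien-2-yl]-3-methyl-4-(trimethylstannyl)-5,6-dihydro-2H-pyran-2-one | CC1=C([Sn](C)(C)C)CC(OC1=O)/C(C)=C/CC/C(=C\CO)CO[Si](C)(C)C(C)(C)C | intermediate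
17 | C9 methanesulfonate of 16 | CC1=C([Sn](C)(C)C)CC(OC1=O)/C(C)=C/CC/C(=C\COS(C)(=O)=O)CO[Si](C)(C)C(C)(C)C | intermediate (not isolated)
18 | rac-6-[(2E,6E)-8-chloro-6-{[(tert-butyldimethylsilyl)oxy]methyl}octa-2,6-dien-2-yl]-3-methyl-4-(trimethylstannyl)-5,6-dihydro-2H-pyran-2-one | CC1=C([Sn](C)(C)C)CC(OC1=O)/C(C)=C/CC/C(=C\CCl)CO[Si](C)(C)C(C)(C)C | intermediate
19 | lactol (2-hydroxy-5,6-dihydro-2H-pyran) from half-reduction of 18 | CC1=C([Sn](C)(C)C)CC(OC1O)/C(C)=C/CC/C(=C\CCl)CO[Si](C)(C)C(C)(C)C | intermediate (not isolated)
20 | rac-(2E,6E,10E)-10-{[(tert-butyldimethylsilyl)oxy]methyl}-12-chloro-2,6-dimethyl-3-(trimethylstannyl)dodeca-2,6,10-triene-1,5-diol | OC/C(C)=C(/[Sn](C)(C)C)CC(O)/C(C)=C/CC/C(=C\CCl)CO[Si](C)(C)C(C)(C)C | intermediate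
21 | rac-(2E,6E,10E)-1-[(tert-butyldimethylsilyl)oxy]-10-{[(tert-butyldimethylsilyl)oxy]methyl}-12-chloro-2,6-dimethyl-3-(trimethylstannyl)dodeca-2,6,10-trien-5-ol | CC(C)(C)[Si](C)(C)OC/C(C)=C(/[Sn](C)(C)C)CC(O)/C(C)=C/CC/C(=C\CCl)CO[Si](C)(C)C(C)(C)C | intermediate
22 | (2E,6E,10E)-1-[(tert-butyldimethylsilyl)oxy]-10-{[(tert-butyldimethylsilyl)oxy]methyl}-12-chloro-2,6-dimethyl-3-(trimethylstannyl)dodeca-2,6,10-trien-5-one (precursor of the key step) | ClC/C=C(/CO[Si](C)(C)C(C)(C)C)CC/C=C(\C)C(=O)C/C(=C(/C)CO[Si](C)(C)C(C)(C)C)[Sn](C)(C)C | intermediate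
23 | (2E,6E,9Z)-6-{[(tert-butyldimethylsilyl)oxy]methyl}-9-{1-[(tert-butyldimethylsilyl)oxy]propan-2-ylidene}-2-methylcyclodeca-2,6-dien-1-one (product of the key step) | CC(C)(C)[Si](C)(C)OC/C1=C/C/C(=C(\C)CO[Si](C)(C)C(C)(C)C)CC(=O)/C(C)=C/CC1 | intermediate
24 | (2E,6E,9Z)-6-(hydroxymethyl)-9-(1-hydroxypropan-2-ylidene)-2-methylcyclodeca-2,6-dien-1-one | OC/C1=C/C/C(=C(\C)CO)CC(=O)/C(C)=C/CC1 | intermediate
25 | (8S,11R)-8,11-spiro-epoxide of 24, C1=C10 alkene intact | OC/C1=C/C[C@@]3(CC(=O)/C(C)=C/CC1)O[C@]3(C)CO | intermediate (not isolated)
26 | bis-epoxy diol: (1R,10R)-1,10-oxirane, (8S,11R)-8,11-spiro-oxirane, E-enone, free C1′ and C12 hydroxyls | OC[C@]12CC/C=C(\C)C(=O)C[C@]3(C[C@H]1O2)O[C@]3(C)CO | intermediate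
27 | CNP0185847.3, diacetate of 26 (1R,10R,8S,11R) | CC(=O)OC[C@]12CC/C=C(\C)C(=O)C[C@]3(C[C@H]1O2)O[C@]3(C)COC(C)=O | target

## Step count and risks

Total step count: 18. Longest linear sequence: 18 steps, from 1 to 27; 6, 8 and 10 are purchased.

Step 15 (key step). Transmetalation of the fully substituted alkenylstannane is likely to be slow. The allylpalladium intermediate may then be lost to intermolecular coupling or reduction, the C–Sn bond may be lost by protodestannylation, and enolisation towards C7 may move the C8=C11 alkene into conjugation with the ketone. Fallback: close the ring one oxidation level lower. Setting out from 21, the same allyl–alkenyl coupling (Pd2(dba)3, AsPh3, CuI, DMF, high dilution; CuI may now be used in stoichiometric amount because no acidic C7–H is present) would give the macrocyclic C6 carbinol F1. Dess–Martin oxidation of F1 comes back to the route at 23.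

Step 17. The second epoxidation may show poor facial selectivity if the conformation of the mono-epoxidised ring opposes the reagent. The C12 hydroxyl may be withdrawn into a cyclic hemiketal with the C6 carbonyl, and the Lewis-acidic titanium alkoxide may open the tetrasubstituted oxirane or trigger β-elimination at C7. Fallback: carry C6 as a silylated carbinol through ring closure and epoxidation, so that no ketone is present. Setting out from 21, TBSOTf and 2,6-lutidine would give the tris-silyl ether F2. The palladium-catalysed ring closure of step 15 would give the macrocyclic tris-silyl ether F3. Brief HF·pyridine at 0 °C (primary ethers only) would give the C6-silylated macrocyclic diol F4. The same Sharpless conditions would give the C6-silylated bis-epoxy diol F5 as two C6 epimers. Bu4NF buffered with AcOH would give the bis-epoxy triol F6. MnO2, which oxidises only the allylic secondary hydroxyl, converges both epimers and comes back to the route at 26.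

Step 10. Zerovalent palladium may ionise the allylic C6–O bond of the lactone, or the triflate may couple with the stannane as it forms, while the hindered tetrasubstituted triflate itself reacts slowly. Fallback: introduce tin by conjugate addition–elimination without palladium. Setting out from 14, [Me3SnCu(SPh)]Li in THF at −78 to −20 °C would give the stannyl lactone 4-methoxybenzyl ether F7. DDQ cleavage of the ether, to which the electron-poor β-stannyl enoate should be inert, comes back to the route at 16.

Step 12. The allylic chloride may be lost by hydride displacement, or the reduction may stop at the lactol. Fallback: install the chloride after the reduction. Setting out from 16, Et3SiCl and imidazole would give the C9 triethylsilyl ether F8. iBu2AlH would give the stannyl diol F9. TBSCl and imidazole would give the C12 silyl ether F10. Pyridinium 4-toluenesulfonate in MeOH at 0 °C would remove only the triethylsilyl group and give the C6,C9-diol F11. MsCl, LiCl and collidine, which convert the primary allylic hydroxyl before the secondary one, come back to the route at 21.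

Further compounds
F1 | step 15 | macrocyclic C6 carbinol, (2E,6E,9Z)-cyclodecadienol analogue of 23 | CC(C)(C)[Si](C)(C)OC/C1=C/C/C(=C(\C)CO[Si](C)(C)C(C)(C)C)CC(O)/C(C)=C/CC1
F2 | step 17 | C6-O-tert-butyldimethylsilyl ether of 21 (tris-silyl ether) | CC(C)(C)[Si](C)(C)OC/C(C)=C(/[Sn](C)(C)C)CC(O[Si](C)(C)C(C)(C)C)/C(C)=C/CC/C(=C\CCl)CO[Si](C)(C)C(C)(C)C
F3 | step 17 | macrocyclic tris-silyl ether (C6 carbinol level, ring as in 23) | CC(C)(C)[Si](C)(C)OC/C1=C/C/C(=C(\C)CO[Si](C)(C)C(C)(C)C)CC(O[Si](C)(C)C(C)(C)C)/C(C)=C/CC1
F4 | step 17 | C6-silylated macrocyclic diol (free C1′ and C12 hydroxyls) | OC/C1=C/C/C(=C(\C)CO)CC(O[Si](C)(C)C(C)(C)C)/C(C)=C/CC1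
F5 | step 17 | C6-silylated bis-epoxy diol, oxiranes configured as in 26, both C6 epimers | OC[C@]12CC/C=C(\C)C(O[Si](C)(C)C(C)(C)C)C[C@]3(C[C@H]1O2)O[C@]3(C)CO
F6 | step 17 | bis-epoxy triol, oxiranes configured as in 26, both C6 epimers | OC[C@]12CC/C=C(\C)C(O)C[C@]3(C[C@H]1O2)O[C@]3(C)CO
F7 | step 10 | stannyl lactone 4-methoxybenzyl ether (16 with C9-O-PMB) | CC1=C([Sn](C)(C)C)CC(OC1=O)/C(C)=C/CC/C(=C\COCc2ccc(OC)cc2)CO[Si](C)(C)C(C)(C)C
F8 | step 12 | C9 triethylsilyl ether of 16 | CC1=C([Sn](C)(C)C)CC(OC1=O)/C(C)=C/CC/C(=C\CO[Si](CC)(CC)CC)CO[Si](C)(C)C(C)(C)C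
F9 | step 12 | stannyl 1,5-diol with C9 triethylsilyl ether | OC/C(C)=C(/[Sn](C)(C)C)CC(O)/C(C)=C/CC/C(=C\CO[Si](CC)(CC)CC)CO[Si](C)(C)C(C)(C)C
F10 | step 12 | C12 tert-butyldimethylsilyl ether of F9 | CC(C)(C)[Si](C)(C)OC/C(C)=C(/[Sn](C)(C)C)CC(O)/C(C)=C/CC/C(=C\CO[Si](CC)(CC)CC)CO[Si](C)(C)C(C)(C)C
F11 | step 12 | C6,C9-diol (21 with hydroxyl in place of chlorine) | CC(C)(C)[Si](C)(C)OC/C(C)=C(/[Sn](C)(C)C)CC(O)/C(C)=C/CC/C(=C\CO)CO[Si](C)(C)C(C)(C)C
A1 | alternative 1 | acyclic bis-epoxy diol with the four stereocentres of 27, C5 (E)-alkenyl iodide, C6 as silyloxymethylene | CC(C)(C)[Si](C)(C)OCC[C@]3(C[C@H]1O[C@@]1(CO)CC/C=C(\C)I)O[C@]3(C)CO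
A2 | alternative 1 | acyclic skipped dienediol, substrate of the twofold epoxidation | CC(C)(C)[Si](C)(C)OCC/C(=C(/C)CO)C/C=C(/CO)CC/C=C(\C)I
A3 | alternative 2 | ten-membered enol triflate: C1 methyl cis to C9, C10 triflate, C6 PMB ether, C8 TBS ether, C4=C5 E | C\C1=C(OS(=O)(=O)C(F)(F)F)/C[C@H](O[Si](C)(C)C(C)(C)C)C[C@@H](OCc2ccc(OC)cc2)/C(C)=C/CC1
A4 | alternative 2 | 1-isopropenyl-2-methyl-2-vinylcyclohexan-1-ol with 3-PMB ether and 5-TBS ether, isopropenyl and vinyl trans (diastereomer assumed for a chair transition state) | CC(=C)[C@@]1(O)C[C@H](O[Si](C)(C)C(C)(C)C)C[C@@H](OCc2ccc(OC)cc2)[C@]1(C)C=C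
A5 | alternative 3 | cyclodeca-dienone with E C4=C5, ring-cis C1=C10 bearing CH2OTBS on C1, and the methyl acrylate unit on C8 | O=C1C[C@H](C(=C)C(=O)OC)C/C=C(/CO[Si](C)(C)C(C)(C)C)CC/C=C1\C
A6 | alternative 3 | tricyclic enone–cyclobutene photoadduct, cis,anti,cis ring fusion with the cyclobutane anti to the C8 side chain (assumed) | O=C1C[C@H](C(=C)C(=O)OC)C[C@@H]2[C@@]1(C)[C@H]3CC[C@@]23CO[Si](C)(C)C(C)(C)C
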